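**Plan**
The target is cut at the ester bond C(=O)–OCH2 into a western acid 23 (cyclohexene, isopropyl and side chain cis) and an eastern diol 44 (cyclohexane cis-fused to an oxepinone).
In the western ring the two ring CH2 carbons are cut away from the alkene carbon that carries CH2OH and from the CH that carries isopropyl. The four ring carbons that remain (C=O, CH=, C(CH2OR)=, CH-iPr) are a cyclobutenone, whose strained acyl–CH(iPr) bond opens when a vinyl anion adds (4π opening, then 6π closure).
The enone so formed fixes the cis stereochemistry (hydride anti to isopropyl, ligand-controlled kinetic resolution) and the place of the ring alkene (enolate, triflate, CO); a Wittig reaction builds the side chain.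
The eastern ring starts from (S)-4-isopropylcyclohex-2-enone: an allene [2+2] photocycloaddition locks two cis C–C bonds anti to isopropyl, the ketone takes CH2OH from the convex face, the cyclobutane is cleaved to CHO/CO2H, and ring-closing metathesis builds the oxepinone.
The halves are joined by esterification and freed in one fluoride step.

Key step: step 2

Assumption: the sense of induction of the two chiral catalysts ((S)-DTBM-SEGPHOS/CuH in step 3, the (S)-prolinol ether in step 13) is taken from the closest known substrates; the mirror-image catalyst would be used if the sense were opposite.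
Abbreviations: TBS = tert-butyldimethylsilyl, TBDPS = tert-butyldiphenylsilyl, TMSE = 2-(trimethylsilyl)ethyl, Tf = trifluoromethanesulfonyl.

**Western fragment**

Step 1
Reactants: 1 N,N,3-trimethylbutanamide; 2 tert-butyl(dimethyl)(prop-2-yn-1-yloxy)silane
Product: 3 rac-3-(TBS-oxymethyl)-4-(propan-2-yl)cyclobut-2-en-1-one
Conditions: Tf2O, 2,4,6-collidine, ClCH2CH2Cl, -15 °C to 80 °C; then aq. NaHCO3, rt
Reagents that add atoms: water, O
Why: Keteniminium–alkyne [2+2] cycloaddition, in which the keteniminium triflate from 1 adds across the terminal alkyne with its iminium carbon at the unsubstituted alkyne carbon, and hydrolysis of the cyclobuteniminium salt should give the racemic cyclobutenone.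

Step 2
Reactants: 3 rac-3-(TBS-oxymethyl)-4-(propan-2-yl)cyclobut-2-en-1-one; 4 tetraethenylstannane
Product: 9 rac-3-(TBS-oxymethyl)-4-(propan-2-yl)cyclohex-2-en-1-one, via ethenyllithium 5 (not isolated), via lithium cyclobutenolate 6 (not isolated), via lithium trienolate 7 (not isolated), via lithium cyclohexadienolate 8 (not isolated)
Conditions: 4 (0.3 equiv), MeLi (1.2 equiv), Et2O, 0 °C; add 3 in THF at -78 °C; warm to 25 °C; H2O
Reagents that add atoms: none
Why: Vinyllithium 5 should add 1,2 to the carbonyl of 3 (the ring β-carbon is fully substituted, so 1,4-addition is disfavoured), which makes the bond between the carbonyl carbon and the vinyl CH. The strained cyclobutenolate 6 then opens by oxy-anion-accelerated conrotatory 4π cleavage of the ring bond between the carbinol carbon and CH-iPr; the oxido group rotates outward, which turns the vinyl group inward and gives trienolate 7 with the vinyl group cis to the rest of the chain. Disrotatory 6π electrocyclisation of 7 closes the six-membered ring by joining the vinyl CH2 to the isopropyl-bearing carbon, and protonation of dienolate 8 at the former vinyl CH gives the conjugated enone. The closest known reaction type is the ring expansion of cyclobutenones to cyclohexenones by addition of alkenyllithium reagents followed by this 4π-opening/6π-closure cascade. The only new stereocentre (CH-iPr) arises from an achiral triene and is racemic; it is sorted in step 3. The selectivity needed is carbonyl addition and outward rotation of the oxido group, both inherent to the substrate, and the cascade leaves the enone C=C where the later enolate, and so the ring alkene of the target, must sit.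

Step 3
Reactants: 9 rac-3-(TBS-oxymethyl)-4-(propan-2-yl)cyclohex-2-en-1-one
Product: 11 (3S,4R)-3-(TBS-oxymethyl)-4-(propan-2-yl)cyclohex-1-en-1-yl trifluoromethanesulfonate, via silyl enol ether 10 (not isolated)
Conditions: Cu(OAc)2·H2O (3 mol%), (S)-DTBM-SEGPHOS (3 mol%), PhMe2SiH (0.55 equiv), toluene, 0 °C, to about half conversion; then CsF, PhNTf2, DME, rt; chromatography
Reagents that add atoms: N-phenylbis(trifluoromethanesulfonimide), O=S(=O)(N(c1ccccc1)S(=O)(=O)C(F)(F)F)C(F)(F)F
Why: Ligand-controlled CuH 1,4-hydrosilylation used as a kinetic resolution: in the (4R)-enone the β-face preferred by the catalyst is also the face anti to the pseudoaxial isopropyl group, so hydride should enter trans to isopropyl and set the cis relationship, the mismatched (4S)-enone is left behind, and fluoride-triggered O-triflation of 10 fixes the double bond on the side of the new stereocentre.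

Step 4
Reactants: 11 (3S,4R)-3-(TBS-oxymethyl)-4-(propan-2-yl)cyclohex-1-en-1-yl trifluoromethanesulfonate
Product: 12 methyl (3S,4R)-3-(TBS-oxymethyl)-4-(propan-2-yl)cyclohex-1-ene-1-carboxylate
Conditions: Pd(OAc)2 (5 mol%), Ph2P(CH2)3PPh2, CO (1 atm), Et3N, MeOH/DMF, 60 °C
Reagents that add atoms: carbon monoxide, [C-]#[O+]; methanol, CO
Why: Pd-catalysed alkoxycarbonylation of the vinyl triflate (oxidative addition, CO insertion, methanolysis) should place the future CH2OH carbon on the alkene carbon without touching the stereocentres.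

Step 5
Reactants: 12 methyl (3S,4R)-3-(TBS-oxymethyl)-4-(propan-2-yl)cyclohex-1-ene-1-carboxylate
Product: 13 [(3S,4R)-3-(TBS-oxymethyl)-4-(propan-2-yl)cyclohex-1-en-1-yl]methanol
Conditions: iBu2AlH (2.5 equiv), CH2Cl2, -78 °C; Rochelle salt
Reagents that add atoms: none
Why: Hydride reduction of the conjugated ester by iBu2AlH is 1,2-selective and should give the allylic alcohol.

Step 6
Reactants: 13 [(3S,4R)-3-(TBS-oxymethyl)-4-(propan-2-yl)cyclohex-1-en-1-yl]methanol
Product: 14 TBDPS ether of 13 (ring CH2O-TBDPS; side CH2O-TBS)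
Conditions: t-BuPh2SiCl, imidazole, DMF, rt
Reagents that add atoms: tert-butyl(chloro)diphenylsilane, CC(C)(C)[Si](Cl)(c1ccccc1)c1ccccc1
Why: Silylation of the primary allylic alcohol gives an ether that outlasts the TBS group under acid.

Step 7
Reactants: 14 TBDPS ether of 13
Product: 15 [(1S,6R)-3-(TBDPS-oxymethyl)-6-(propan-2-yl)cyclohex-2-en-1-yl]methanol
Conditions: PPTS, EtOH, 45 °C
Reagents that add atoms: none
Why: Acid-catalysed ethanolysis should remove the primary TBS ether much faster than the bulkier TBDPS ether.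

Step 8
Reactants: 15 [(1S,6R)-3-(TBDPS-oxymethyl)-6-(propan-2-yl)cyclohex-2-en-1-yl]methanol
Product: 16 (1S,6R)-3-(TBDPS-oxymethyl)-6-(propan-2-yl)cyclohex-2-ene-1-carbaldehyde
Conditions: Dess–Martin periodinane, NaHCO3, CH2Cl2, 0 °C; used at once
Reagents that add atoms: none
Why: Dess–Martin oxidation under buffered, non-basic conditions should give the β,γ-unsaturated aldehyde without epimerisation or double-bond migration.

Step 9
Reactants: 17 (2-hydroxyethyl)triphenylphosphonium bromide
Product: 18 (2-TBS-oxyethyl)triphenylphosphonium bromide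
Conditions: t-BuMe2SiCl, imidazole, CH2Cl2, rt
Reagents that add atoms: tert-butyl(chloro)dimethylsilane, CC(C)(C)[Si](C)(C)Cl
Why: Routine O-silylation of the primary alcohol of the phosphonium salt.

Step 10
Reactants: 18 (2-TBS-oxyethyl)triphenylphosphonium bromide; 19 prop-2-en-1-yl carbonochloridate
Product: 21 prop-2-en-1-yl 3-(TBS-oxy)-2-(triphenyl-λ5-phosphanylidene)propanoate, via non-stabilised ylide 20 (not isolated)
Conditions: KN(SiMe3)2 (2.05 equiv), THF, -78 °C; then 19 (1.0 equiv), -78 °C to rt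
Reagents that add atoms: none
Why: C-acylation of the non-stabilised ylide 20 by the chloroformate, then deprotonation of the acylphosphonium salt by the second equivalent of base, should give the ester-stabilised ylide.

Step 11
Reactants: 16 (1S,6R)-3-(TBDPS-oxymethyl)-6-(propan-2-yl)cyclohex-2-ene-1-carbaldehyde; 21 prop-2-en-1-yl 3-(TBS-oxy)-2-(triphenyl-λ5-phosphanylidene)propanoate
Product: 22 prop-2-en-1-yl (2E)-2-(TBS-oxymethyl)-3-[(1S,6R)-3-(TBDPS-oxymethyl)-6-(propan-2-yl)cyclohex-2-en-1-yl]prop-2-enoate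
Conditions: toluene, 60 °C
Reagents that add atoms: none
Why: Wittig olefination with an α-substituted ester-stabilised ylide should give the trisubstituted alkene with the ring carbon trans to the ester (E), and the neutral ylide should leave the doubly allylic stereocentre intact.

Step 12
Reactants: 22 allyl ester
Product: 23 (2E)-2-(TBS-oxymethyl)-3-[(1S,6R)-3-(TBDPS-oxymethyl)-6-(propan-2-yl)cyclohex-2-en-1-yl]prop-2-enoic acid
Conditions: Pd(PPh3)4 (5 mol%), morpholine, THF, rt
Reagents that add atoms: none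
Why: Allyl transfer through a π-allyl complex of zerovalent palladium to morpholine frees the acid without touching the silyl ethers.

**Eastern fragment**

Step 13
Reactants: 24 3-methylbutanal; 25 but-3-en-2-one
Product: 26 (2S)-5-oxo-2-(propan-2-yl)hexanal
Conditions: (S)-α,α-diphenylprolinol methyl ether (5 mol%), ethyl 3,4-dihydroxybenzoate (20 mol%), neat, 4 °C
Reagents that add atoms: none
Why: Enamine-catalysed Michael addition, in which the prolinol ether shields one enamine face and should set the α-stereocentre as S.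

Step 14
Reactants: 26 (2S)-5-oxo-2-(propan-2-yl)hexanal
Product: 27 (4S)-4-(propan-2-yl)cyclohex-2-en-1-one
Conditions: LiOH (0.2 equiv), i-PrOH, rt
Reagents that add atoms: none
Why: Intramolecular aldol condensation of the methyl ketone onto the aldehyde under mild base should give the enone without racemising the γ-stereocentre.

Step 15
Reactants: 27 (4S)-4-(propan-2-yl)cyclohex-2-en-1-one; 28 propa-1,2-diene
Product: 29 (1R,5S,6S)-8-methylidene-5-(propan-2-yl)bicyclo[4.2.0]octan-2-one
Conditions: hν (450 W Hg lamp, Pyrex), excess 28, THF, -78 °C; basic alumina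
Reagents that add atoms: none
Why: Enone–allene [2+2] photocycloaddition: head-to-head regiochemistry places the methylidene carbon on the enone α-carbon, the allene adds anti to the isopropyl group and the four-membered ring is cis-fused (any trans-fused adduct epimerises on alumina), so both new C–C bonds are cis to each other and trans to isopropyl.

Step 16
Reactants: 29 photoadduct; 30 (chloromethyl)dimethyl(propan-2-yloxy)silane
Product: 33 (1R,2R,5S,6S)-2-(hydroxymethyl)-8-methylidene-5-(propan-2-yl)bicyclo[4.2.0]octan-2-ol, via Grignard reagent 31 (not isolated), via β-hydroxysilane 32 (not isolated)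
Conditions: 30, Mg, THF, rt; CeCl3, THF, -78 °C, add 29, to 0 °C; then KF, KHCO3, 30% H2O2, MeOH/THF, rt
Reagents that add atoms: hydrogen peroxide, OO
Why: Nucleophilic hydroxymethylation: the organocerium from 31 should add to the ketone from the convex face (anti to the cyclobutane), which puts CH2 trans and OH cis to the ring-fusion C–C bond, and the Tamao oxidation turns C–Si into C–OH with no change at carbon.

Step 17
Reactants: 33 diol
Product: 34 (1R,2R,5S,6S)-2',2'-dimethyl-8-methylidene-5-(propan-2-yl)spiro[bicyclo[4.2.0]octane-2,4'-[1,3]dioxolane]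
Conditions: 2,2-dimethoxypropane, PPTS, CH2Cl2, rt
Reagents that add atoms: 2,2-dimethoxypropane, COC(C)(C)OC
Why: Acetonide formation ties up the tertiary and the primary hydroxyl, which blocks retro-aldol opening in steps 18 to 20.

Step 18
Reactants: 34 acetonide
Product: 35 cyclobutanone (1S,2R,5S,6S)-2',2'-dimethyl-5-(propan-2-yl)spiro[bicyclo[4.2.0]octane-2,4'-[1,3]dioxolan]-8-one
Conditions: O3, CH2Cl2, -78 °C; PPh3
Reagents that add atoms: ozone, [O-][O+]=O
Why: Ozonolysis of the 1,1-disubstituted alkene with reductive work-up gives the cyclobutanone.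

Step 19
Reactants: 35 cyclobutanone
Product: 36 trimethylsilyl enol ether of 35 (C7=C8 double bond; OSiMe3 on C8)
Conditions: LiN(iPr)2, THF, -78 °C; Me3SiCl; non-aqueous work-up
Reagents that add atoms: chlorotrimethylsilane, C[Si](C)(C)Cl
Why: Kinetic deprotonation should occur at the cyclobutanone CH2 (the ring-fusion CH is hindered and would give a strained enolate), and O-silylation gives the enol ether.

Step 20
Reactants: 36 silyl enol ether
Product: 37 (5R,6S,7S,8S)-7-formyl-2,2-dimethyl-8-(propan-2-yl)-1,3-dioxaspiro[4.5]decane-6-carboxylic acid (drawn open; expected largely as the lactol)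
Conditions: O3, CH2Cl2, -78 °C; Me2S, to rt; aq. NaH2PO4
Reagents that add atoms: ozone, [O-][O+]=O
Why: Ozonolysis of the silyl enol ether cleaves the four-membered ring regiospecifically, the oxygen-bearing carbon becoming the carboxylic acid and the other carbon the aldehyde, both still cis on the cyclohexane.

Step 21
Reactants: 37 aldehyde acid
Product: 38 (5R,6S,7S,8S)-7-ethenyl-2,2-dimethyl-8-(propan-2-yl)-1,3-dioxaspiro[4.5]decane-6-carboxylic acid
Conditions: Ph3PCH3Br (3.2 equiv), KN(SiMe3)2 (3 equiv), THF, 0 °C to rt; work-up at pH 4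
Reagents that add atoms: methyltriphenylphosphonium bromide, C[P+](c1ccccc1)(c1ccccc1)c1ccccc1.[Br-]
Why: Wittig methylenation of the aldehyde (released from the lactol) with excess ylide, the carboxylate being inert.

Step 22
Reactants: 39 2-(bromomethyl)prop-2-enoic acid; 40 2-(trimethylsilyl)ethanol
Product: 41 2-(trimethylsilyl)ethyl 2-(bromomethyl)prop-2-enoate
Conditions: N,N'-dicyclohexylcarbodiimide, DMAP (5 mol%), CH2Cl2, 0 °C
Reagents that add atoms: none
Why: Steglich esterification gives the fluoride-labile ester of the alkylating agent.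

Step 23
Reactants: 38 vinyl acid; 41 2-(trimethylsilyl)ethyl 2-(bromomethyl)prop-2-enoate
Product: 42 2-[(TMSE-oxy)carbonyl]prop-2-en-1-yl ester of 38
Conditions: Cs2CO3, DMF, 0 °C to rt
Reagents that add atoms: none
Why: O-alkylation of the caesium carboxylate by the allylic bromide (direct and allylic displacement give the same ester).

Step 24
Reactants: 42 diene ester
Product: 43 acetonide of 44 (spiro-dioxolane on the carbinol carbon; otherwise as 44)
Conditions: second-generation Grubbs catalyst RuCl2(=CHPh)(H2IMes)(PCy3) (10 mol%), toluene (2 mM), 80 °C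
Reagents that add atoms: none
Why: Ring-closing metathesis between the vinyl group and the 1,1-disubstituted acrylate alkene should close the seven-membered lactone, and the ring enforces the alkene geometry of the target (ring carbon cis to CH2O).

Step 25
Reactants: 43 lactone acetonide
Product: 44 2-(trimethylsilyl)ethyl (5aR,6S,9R,9aS)-9-hydroxy-9-(hydroxymethyl)-1-oxo-6-(propan-2-yl)-1,3,5a,6,7,8,9,9a-octahydro-2-benzoxepine-4-carboxylate
Conditions: AcOH/THF/H2O (3:1:1), 40 °C
Reagents that add atoms: none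
Why: Mild acid hydrolysis of the acetonide frees the 1,2-diol and leaves the lactone and the TMSE ester alone.

**Union**

Step 26
Reactants: 23 western acid; 44 eastern diol
Product: 45 fully protected ester (primary OH of 44 acylated by 23)
Conditions: 2,4,6-trichlorobenzoyl chloride, Et3N, THF, rt; then 44, DMAP, toluene, rt
Reagents that add atoms: none
Why: Yamaguchi esterification, in which the mixed anhydride of 23 acylates the primary alcohol while the tertiary alcohol is too hindered to react.

Step 27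
Reactants: 45 fully protected ester
Product: 46 CNP0361406.7
Conditions: Bu4NF, AcOH (1:1), THF, 0 °C to rt
Reagents that add atoms: none
Why: Fluoride should cleave both silyl ethers and trigger β-elimination of the 2-(trimethylsilyl)ethyl ester, giving the free acid and the two allylic alcohols.

**Compound list**
1 | N,N,3-trimethylbutanamide | CC(C)CC(=O)N(C)C | starting material
2 | tert-butyl(dimethyl)(prop-2-yn-1-yloxy)silane | C#CCO[Si](C)(C)C(C)(C)C | starting material
3 | rac-3-(TBS-oxymethyl)-4-(propan-2-yl)cyclobut-2-en-1-one | O=C1C=C(CO[Si](C)(C)C(C)(C)C)C1C(C)C | intermediate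
4 | tetraethenylstannane | C=C[Sn](C=C)(C=C)C=C | starting material
5 | ethenyllithium | [Li]C=C | intermediate
6 | lithium 1-ethenyl-3-(TBS-oxymethyl)-4-(propan-2-yl)cyclobut-2-en-1-olate (vinyl anti to isopropyl expected) | [Li]OC1(C=C)C=C(CO[Si](C)(C)C(C)(C)C)C1C(C)C | intermediate
7 | lithium 5-(TBS-oxymethyl)-7-methylocta-1,3,5-trien-3-olate (vinyl cis to C-5) | [Li]O/C(C=C)=C/C(CO[Si](C)(C)C(C)(C)C)=CC(C)C | intermediate
8 | lithium 5-(TBS-oxymethyl)-4-(propan-2-yl)cyclohexa-1,5-dien-1-olate | [Li]OC1=CCC(C(C)C)C(CO[Si](C)(C)C(C)(C)C)=C1 | intermediate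
9 | rac-3-(TBS-oxymethyl)-4-(propan-2-yl)cyclohex-2-en-1-one | O=C1C=C(CO[Si](C)(C)C(C)(C)C)C(C(C)C)CC1 | intermediate
10 | {[(3S,4R)-3-(TBS-oxymethyl)-4-(propan-2-yl)cyclohex-1-en-1-yl]oxy}(dimethyl)phenylsilane | CC(C)[C@H]1CCC(O[Si](C)(C)c2ccccc2)=C[C@H]1CO[Si](C)(C)C(C)(C)C | intermediate
11 | (3S,4R)-3-(TBS-oxymethyl)-4-(propan-2-yl)cyclohex-1-en-1-yl trifluoromethanesulfonate | CC(C)[C@H]1CCC(OS(=O)(=O)C(F)(F)F)=C[C@H]1CO[Si](C)(C)C(C)(C)C | intermediate
12 | methyl (3S,4R)-3-(TBS-oxymethyl)-4-(propan-2-yl)cyclohex-1-ene-1-carboxylate | CC(C)[C@H]1CCC(C(=O)OC)=C[C@H]1CO[Si](C)(C)C(C)(C)C | intermediate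
13 | [(3S,4R)-3-(TBS-oxymethyl)-4-(propan-2-yl)cyclohex-1-en-1-yl]methanol | CC(C)[C@H]1CCC(CO)=C[C@H]1CO[Si](C)(C)C(C)(C)C | intermediate
14 | tert-butyl{[(3S,4R)-3-(TBS-oxymethyl)-4-(propan-2-yl)cyclohex-1-en-1-yl]methoxy}diphenylsilane | CC(C)[C@H]1CCC(CO[Si](c2ccccc2)(c2ccccc2)C(C)(C)C)=C[C@H]1CO[Si](C)(C)C(C)(C)C | intermediate
15 | [(1S,6R)-3-(TBDPS-oxymethyl)-6-(propan-2-yl)cyclohex-2-en-1-yl]methanol | CC(C)[C@H]1CCC(CO[Si](c2ccccc2)(c2ccccc2)C(C)(C)C)=C[C@H]1CO | intermediate
16 | (1S,6R)-3-(TBDPS-oxymethyl)-6-(propan-2-yl)cyclohex-2-ene-1-carbaldehyde | CC(C)[C@H]1CCC(CO[Si](c2ccccc2)(c2ccccc2)C(C)(C)C)=C[C@H]1C=O | intermediate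
17 | (2-hydroxyethyl)triphenylphosphonium bromide | OCC[P+](c1ccccc1)(c1ccccc1)c1ccccc1.[Br-] | starting material
18 | (2-TBS-oxyethyl)triphenylphosphonium bromide | CC(C)(C)[Si](C)(C)OCC[P+](c1ccccc1)(c1ccccc1)c1ccccc1.[Br-] | intermediate
19 | prop-2-en-1-yl carbonochloridate | C=CCOC(=O)Cl | starting material
20 | (2-TBS-oxyethylidene)triphenyl-λ5-phosphane | CC(C)(C)[Si](C)(C)OCC=P(c1ccccc1)(c1ccccc1)c1ccccc1 | intermediate
21 | prop-2-en-1-yl 3-(TBS-oxy)-2-(triphenyl-λ5-phosphanylidene)propanoate | C=CCOC(=O)C(CO[Si](C)(C)C(C)(C)C)=P(c1ccccc1)(c1ccccc1)c1ccccc1 | intermediate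
22 | prop-2-en-1-yl (2E)-2-(TBS-oxymethyl)-3-[(1S,6R)-3-(TBDPS-oxymethyl)-6-(propan-2-yl)cyclohex-2-en-1-yl]prop-2-enoate | CC(C)[C@H]1CCC(CO[Si](c2ccccc2)(c2ccccc2)C(C)(C)C)=C[C@H]1/C=C(\CO[Si](C)(C)C(C)(C)C)C(=O)OCC=C | intermediate
23 | (2E)-2-(TBS-oxymethyl)-3-[(1S,6R)-3-(TBDPS-oxymethyl)-6-(propan-2-yl)cyclohex-2-en-1-yl]prop-2-enoic acid | CC(C)[C@H]1CCC(CO[Si](c2ccccc2)(c2ccccc2)C(C)(C)C)=C[C@H]1/C=C(\CO[Si](C)(C)C(C)(C)C)C(=O)O | intermediate
24 | 3-methylbutanal | CC(C)CC=O | starting material
25 | but-3-en-2-one | CC(=O)C=C | starting material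
26 | (2S)-5-oxo-2-(propan-2-yl)hexanal | CC(=O)CC[C@H](C=O)C(C)C | intermediate
27 | (4S)-4-(propan-2-yl)cyclohex-2-en-1-one | CC(C)[C@@H]1CCC(=O)C=C1 | intermediate
28 | propa-1,2-diene | C=C=C | starting material
29 | (1R,5S,6S)-8-methylidene-5-(propan-2-yl)bicyclo[4.2.0]octan-2-one | O=C1CC[C@@H](C(C)C)[C@@H]2CC(=C)[C@@H]21 | intermediate
30 | (chloromethyl)dimethyl(propan-2-yloxy)silane | CC(C)O[Si](C)(C)CCl | starting material
31 | {[dimethyl(propan-2-yloxy)silyl]methyl}magnesium chloride | CC(C)O[Si](C)(C)C[Mg]Cl | intermediate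
32 | (1R,2R,5S,6S)-2-{[dimethyl(propan-2-yloxy)silyl]methyl}-8-methylidene-5-(propan-2-yl)bicyclo[4.2.0]octan-2-ol | CC(C)O[Si](C)(C)C[C@@]1(O)CC[C@@H](C(C)C)[C@@H]2CC(=C)[C@@H]21 | intermediate
33 | (1R,2R,5S,6S)-2-(hydroxymethyl)-8-methylidene-5-(propan-2-yl)bicyclo[4.2.0]octan-2-ol | OC[C@@]1(O)CC[C@@H](C(C)C)[C@@H]2CC(=C)[C@@H]21 | intermediate
34 | (1R,2R,5S,6S)-2',2'-dimethyl-8-methylidene-5-(propan-2-yl)spiro[bicyclo[4.2.0]octane-2,4'-[1,3]dioxolane] | CC1(C)OC[C@@]2(O1)CC[C@@H](C(C)C)[C@@H]3CC(=C)[C@@H]32 | intermediate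
35 | (1S,2R,5S,6S)-2',2'-dimethyl-5-(propan-2-yl)spiro[bicyclo[4.2.0]octane-2,4'-[1,3]dioxolan]-8-one | CC1(C)OC[C@@]2(O1)CC[C@@H](C(C)C)[C@@H]3CC(=O)[C@@H]32 | intermediate
36 | trimethylsilyl enol ether of 35 (C7=C8, OSiMe3 on C8) | CC1(C)OC[C@@]2(O1)CC[C@@H](C(C)C)[C@@H]3C=C(O[Si](C)(C)C)[C@@H]32 | intermediate
37 | (5R,6S,7S,8S)-7-formyl-2,2-dimethyl-8-(propan-2-yl)-1,3-dioxaspiro[4.5]decane-6-carboxylic acid | CC1(C)OC[C@@]2(O1)CC[C@@H](C(C)C)[C@H](C=O)[C@@H]2C(=O)O | intermediate
38 | (5R,6S,7S,8S)-7-ethenyl-2,2-dimethyl-8-(propan-2-yl)-1,3-dioxaspiro[4.5]decane-6-carboxylic acid | CC1(C)OC[C@@]2(O1)CC[C@@H](C(C)C)[C@H](C=C)[C@@H]2C(=O)O | intermediate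
39 | 2-(bromomethyl)prop-2-enoic acid | C=C(CBr)C(=O)O | starting material
40 | 2-(trimethylsilyl)ethanol | C[Si](C)(C)CCO | starting material
41 | 2-(trimethylsilyl)ethyl 2-(bromomethyl)prop-2-enoate | C=C(CBr)C(=O)OCC[Si](C)(C)C | intermediate
42 | 2-[(TMSE-oxy)carbonyl]prop-2-en-1-yl (5R,6S,7S,8S)-7-ethenyl-2,2-dimethyl-8-(propan-2-yl)-1,3-dioxaspiro[4.5]decane-6-carboxylate | CC1(C)OC[C@@]2(O1)CC[C@@H](C(C)C)[C@H](C=C)[C@@H]2C(=O)OCC(=C)C(=O)OCC[Si](C)(C)C | intermediate
43 | acetonide of 44 (2,2-dimethyl-1,3-dioxolane spiro-fused at the carbinol carbon; ring fusion and isopropyl as in 44) | CC1(C)OC[C@@]2(O1)CC[C@@H](C(C)C)[C@@H]3C=C(C(=O)OCC[Si](C)(C)C)COC(=O)[C@@H]32 | intermediate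
44 | 2-(trimethylsilyl)ethyl (5aR,6S,9R,9aS)-9-hydroxy-9-(hydroxymethyl)-1-oxo-6-(propan-2-yl)-1,3,5a,6,7,8,9,9a-octahydro-2-benzoxepine-4-carboxylate | OC[C@@]1(O)CC[C@@H](C(C)C)[C@@H]2C=C(C(=O)OCC[Si](C)(C)C)COC(=O)[C@@H]21 | intermediate
45 | ester of acid 23 with the primary hydroxyl of 44 (TBS, TBDPS and TMSE groups in place) | CC(C)[C@H]1CCC(CO[Si](c2ccccc2)(c2ccccc2)C(C)(C)C)=C[C@H]1/C=C(\CO[Si](C)(C)C(C)(C)C)C(=O)OC[C@@]1(O)CC[C@@H](C(C)C)[C@@H]2C=C(C(=O)OCC[Si](C)(C)C)COC(=O)[C@@H]21 | intermediate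
46 | CNP0361406.7, (5aR,6S,9R,9aS)-9-hydroxy-9-({[(2E)-2-(hydroxymethyl)-3-[(1S,6R)-3-(hydroxymethyl)-6-(propan-2-yl)cyclohex-2-en-1-yl]prop-2-enoyl]oxy}methyl)-1-oxo-6-(propan-2-yl)-1,3,5a,6,7,8,9,9a-octahydro-2-benzoxepine-4-carboxylic acid | CC(C)[C@H]1CCC(CO)=C[C@H]1/C=C(\CO)C(=O)OC[C@@]1(O)CC[C@@H](C(C)C)[C@@H]2C=C(C(=O)O)COC(=O)[C@@H]21 | target

**Step count and risks**
Total: 27 steps. Longest linear sequence: 14 steps (24 to 46 through steps 13–21 and 23–27).

Most likely to fail:

1. Step 2. The lithium alkoxide may be slow to open, or the trienolate may be protonated or oligomerise before the electrocyclic closure. The fallback uses a Stork–Danheiser transposition and does not start from a compound of the route. Commercial 3-ethoxycyclohex-2-en-1-one F1 would be deprotonated (LiN(iPr)2, THF/HMPA, -78 °C) and alkylated with 2-iodopropane to give 3-ethoxy-6-(propan-2-yl)cyclohex-2-en-1-one F2. Addition of (methoxymethoxy)methyllithium (from Bu3SnCH2OCH2OMe and n-BuLi) to the carbonyl and acid work-up (1 M HCl) would give the transposed enone 3-[(methoxymethoxy)methyl]-4-(propan-2-yl)cyclohex-2-en-1-one F3. Stronger acid (HCl, aq. THF, 50 °C) would free 3-(hydroxymethyl)-4-(propan-2-yl)cyclohex-2-en-1-one F4, and silylation (t-BuMe2SiCl, imidazole) comes back to the route at 9, replacing compounds 1 to 8.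

2. Step 3. The catalyst may not distinguish the two enone enantiomers well enough, and hydride delivery syn to isopropyl in the mismatched enantiomer would erode both ee and the cis ratio. The fallback sets out from 9 and removes the need for a resolution. Deconjugation (KOt-Bu, t-BuOH/THF, then cold aq. AcOH) would give the achiral 3-(TBS-oxymethyl)-4-(propan-2-yl)cyclohex-3-en-1-one F5. Enantioselective proton-transfer isomerisation with a cinchona-derived primary amine and a carboxylic acid co-catalyst (toluene, -20 °C) would give (4R)-3-(TBS-oxymethyl)-4-(propan-2-yl)cyclohex-2-en-1-one F6. Substrate-controlled 1,4-hydrosilylation with achiral [(Ph3P)CuH]6 and PhMe2SiH passes through 10, and CsF/PhNTf2 comes back to the route at 11.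

3. Step 11. While the hindered olefination is slow, the doubly allylic stereocentre may epimerise or the ring double bond may move into conjugation with the aldehyde. The fallback sets out from 16 and builds the alkene from an alkyne. Dibromo-olefination (CBr4, PPh3, CH2Cl2, 0 °C) would give tert-butyl{[(3S,4R)-3-(2,2-dibromoethenyl)-4-(propan-2-yl)cyclohex-1-en-1-yl]methoxy}diphenylsilane F7. Treatment with n-BuLi (2 equiv, -78 °C) and then paraformaldehyde would give the propargylic alcohol 3-[(1S,6R)-3-(TBDPS-oxymethyl)-6-(propan-2-yl)cyclohex-2-en-1-yl]prop-2-yn-1-ol F8, which is silylated to its TBS ether F9. Syn-hydrostannation (Bu3SnH, PdCl2(PPh3)2), with tin on the carbon next to CH2OTBS and away from the branched ring carbon, would give the (E)-vinylstannane F10. Iodine (CH2Cl2, 0 °C) would give the vinyl iodide F11 with retention, and carbonylation (Pd(OAc)2, PPh3, CO, allyl alcohol, Et3N) comes back to the route at 22.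

Further compounds
F1 | step 2 | 3-ethoxycyclohex-2-en-1-one | CCOC1=CC(=O)CCC1
F2 | step 2 | 3-ethoxy-6-(propan-2-yl)cyclohex-2-en-1-one | CCOC1=CC(=O)C(C(C)C)CC1
F3 | step 2 | 3-[(methoxymethoxy)methyl]-4-(propan-2-yl)cyclohex-2-en-1-one | COCOCC1=CC(=O)CCC1C(C)C
F4 | step 2 | 3-(hydroxymethyl)-4-(propan-2-yl)cyclohex-2-en-1-one | OCC1=CC(=O)CCC1C(C)C
F5 | step 3 | 3-(TBS-oxymethyl)-4-(propan-2-yl)cyclohex-3-en-1-one | O=C1CCC(C(C)C)=C(CO[Si](C)(C)C(C)(C)C)C1
F6 | step 3 | (4R)-3-(TBS-oxymethyl)-4-(propan-2-yl)cyclohex-2-en-1-one | CC(C)[C@H]1CCC(=O)C=C1CO[Si](C)(C)C(C)(C)C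
F7 | step 11 | tert-butyl{[(3S,4R)-3-(2,2-dibromoethenyl)-4-(propan-2-yl)cyclohex-1-en-1-yl]methoxy}diphenylsilane | CC(C)[C@H]1CCC(CO[Si](c2ccccc2)(c2ccccc2)C(C)(C)C)=C[C@H]1C=C(Br)Br
F8 | step 11 | 3-[(1S,6R)-3-(TBDPS-oxymethyl)-6-(propan-2-yl)cyclohex-2-en-1-yl]prop-2-yn-1-ol | CC(C)[C@H]1CCC(CO[Si](c2ccccc2)(c2ccccc2)C(C)(C)C)=C[C@H]1C#CCO
F9 | step 11 | TBS ether of F8 | CC(C)[C@H]1CCC(CO[Si](c2ccccc2)(c2ccccc2)C(C)(C)C)=C[C@H]1C#CCO[Si](C)(C)C(C)(C)C
F10 | step 11 | (E)-vinylstannane, tributyltin on the carbon bearing CH2OTBS and ring carbon cis to CH2OTBS | CC(C)[C@H]1CCC(CO[Si](c2ccccc2)(c2ccccc2)C(C)(C)C)=C[C@H]1/C=C(\CO[Si](C)(C)C(C)(C)C)[Sn](CCCC)(CCCC)CCCC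
F11 | step 11 | vinyl iodide from F10, iodine in place of tin with the same geometry | CC(C)[C@H]1CCC(CO[Si](c2ccccc2)(c2ccccc2)C(C)(C)C)=C[C@H]1/C=C(\CO[Si](C)(C)C(C)(C)C)I
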